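Late in these runs the target falls behind what its own early readings promise, and we want to know by how much in a flask not yet run.

| setting | Thursday's | Wednesday's | Saturday's | Friday's |
|---|---|---|---|---|
| substrate | 1.00 M | 0.500 M | 1.50 M | 1.00 M |
| reagent | 0.800 M | 0.300 M | 0.800 M | 0.400 M |
| catalyst | 0.00200 M | 0.00200 M | 0.00200 M | 0.00100 M |
| time |  |  |  | 18 min |

- Thursday's run (time / min: [target] / M): 0.72: 0.106; 1.4: 0.148; 2.6: 0.202; 5.0: 0.249; 9.5: 0.304; 18: 0.384
- Wednesday's run (time / min: [target] / M): 0.72: 0.066; 1.4: 0.090; 2.6: 0.133; 5.0: 0.174; 9.5: 0.227; 18: 0.239
- Saturday's run (time / min: [target] / M): 0.72: 0.125; 1.4: 0.173; 2.6: 0.240; 5.0: 0.320; 9.5: 0.409; 18: 0.457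

(each reading ± 0.005 M)

- reaction order in [reagent] at the outset, round the charge of the Thursday's run, defined at two percent of the substrate turned into target
- reaction order in [substrate] at the outset, round the charge of the Thursday's run, defined at two percent of the substrate turned into target (one fixed amount of target, the same in the runs compared)
- target in the Friday's run at 18 min, as a share of the substrate charged

- Overall: substrate + reagent -> target, with catalyst as catalyst.
- Constant volume, constant temperature.
- What is held in complexes is read along with the free species.
- An order is taken over about fifteen percent of the charge, up and down.

Thursday's reading at 2.6 min gives a square time of 63.7 min, the time at which a straight line of target squared against elapsed time, drawn from the start through that reading, reaches the square of 1.00 M, our yardstick for each flask; its two earlier readings give 64.1 min and 63.9 min. Run forward to 18 min, Thursday's square time promises 0.531 M of target. That is below the reagent charge of 0.800 M, the limiting reagent there, so the charge allows it. Yet Thursday's reading is 0.384 M.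

So we treat the square law as the large part and reckon only the correction. The keep factor, last reading over what the clock promised, is 0.722 for Thursday's run. Saturday's square time of 45.1 min gives a keep factor of 0.724, close to Thursday's. Wednesday's square time of 147 min gives 0.683, but its promise of 0.350 M lies above Wednesday's reagent charge of 0.300 M.

Under the square law, the rate at one amount of target goes inversely with the square time. Saturday against Thursday therefore gives us a substrate order of 0.850, and Wednesday, with substrate allowed for, a reagent order of 0.251. Assuming first order in catalyst, which is untested, Friday's square time is 152 min. It promises 0.344 M at 18 min, and Thursday's keep factor brings that to 24.9% of the substrate charged.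

The forecast, made from the same runs, sees “strong product inhibition, with the burst already over”. It gives a reagent order of 0.35 (0.1 to 0.7), a substrate order of 0.75 (0.45 to 1.05), and 26% for Friday (20% to 33%). These numbers differ from ours.

Friday's flask gives 27.1%, inside the forecast's range. The orders are 0.44 in reagent and 0.59 in substrate, so the forecast's substrate order stands above the result and its reagent order below it.

    catalyst + substrate → catalyst-substrate complex (443.4 L mol⁻¹ min⁻¹)
    catalyst-substrate complex + reagent → target + catalyst (368.4 L mol⁻¹ min⁻¹)
    target + reagent → side product (0.2076 L mol⁻¹ min⁻¹)
    catalyst + target ⇌ catalyst-product complex, settled at all times (53.50 L mol⁻¹)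

Friday's shortfall comes from the step from target and reagent to side product: with that step taken away, the same run gives 36.2% instead of 27.1%, a difference of 9.2 percentage points. Friday's square time, before any correction, had promised 34.4%. Carried to Saturday's run with our substrate order, Thursday's square time of 63.7 min puts a quarter of the substrate charged at 6.35 min, and Saturday's flask reaches it at 7.84 min.

Readings and results stem from a simulated flask for substances that don't exist, noise included.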